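**Retrosynthetic overview** (ring numbered as in the target SMILES: C1 = stereocenter, then C2 to C14)
- Target ← ester reduction ← macrocyclic (Z)-enoate ← ring closure at C3=C4 by an intramolecular Still–Gennari olefination. This replaces the usual sulfone or cyanohydrin alkylation macrocyclisation; it closes the ring, sets the C3=C4 geometry and brings in the hydroxymethyl carbon in one step.
- Linear phosphonate aldehyde ← Negishi sp3–sp2 coupling at C8–C9 of a (Z)-homoallylic zinc reagent (C9–C14, C1–C3, side chain) with an (E)-vinyl iodide phosphonate (C4–C8).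
- 11Z alkene ← iron-catalysed, hydroxyl-directed syn-methylmagnesiation of a homopropargylic alcohol made from the methyl ketone of a limonene-derived keto aldehyde (the old limonene methyl becomes C11).
- C1 and the side chain ← (1S,2S,4R)-limonene-1,2-diol: allylic lithiation/prenylation, then glycol cleavage.
- Rings: the cyclohexane of the chiral-pool diol is opened in step 3; the 14-membered ring is the only ring formed, in step 13.

Assumption: diol 1 is bought as the single (1S,2S,4R) isomer (the hydrolysis product of (R)-limonene oxide), and C15 denotes the exocyclic alkene carbon on C1.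

**Step 1**
Reactants: 1 (1S,2S,4R)-1-methyl-4-(prop-1-en-2-yl)cyclohexane-1,2-diol
Product: 2 (3aS,5R,7aS)-2,2,7a-trimethyl-5-(prop-1-en-2-yl)hexahydro-1,3-benzodioxole
Conditions: 2-methoxypropene, PPTS (cat.), CH2Cl2, 0 °C → rt
Reagents that add atoms: 2-methoxypropene, COC(C)=C
Why: Acid-catalysed ketalisation (acetonide formation) is driven by addition to the enol ether, the ring flipping to place both hydroxyls equatorial for the trans-fused dioxolane; no stereocenter is made or touched and the diol is masked for the organolithium step.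

**Step 2**
Reactants: 2 acetonide; 3 1-bromo-3-methylbut-2-ene
Product: 5 (3aS,5R,7aS)-2,2,7a-trimethyl-5-(6-methylhepta-1,5-dien-2-yl)hexahydro-1,3-benzodioxole, via allyllithium 4 (not isolated)
Conditions: n-BuLi, TMEDA, hexane, 0 °C → rt, 20 h; then 3, THF, −78 → 0 °C
Reagents that add atoms: none
Why: Allylic metalation of the isopropenyl methyl by n-BuLi·TMEDA (the reaction that turns limonene into β-bisabolene) gives a 2-substituted allyllithium with equivalent termini, and SN2 alkylation by the primary allylic bromide builds the whole side chain while the tertiary allylic C–H of the stereocenter stays untouched.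

**Step 3**
Reactants: 5
Product: 6 (3R)-3-(6-methylhepta-1,5-dien-2-yl)-6-oxoheptanal
Conditions: H5IO6, THF/H2O, 0 °C → rt
Reagents that add atoms: none
Why: Periodic acid hydrolyses the strained trans-acetonide and then cleaves the 1,2-diol (Malaprade glycol cleavage) without touching the isolated alkenes, so the old limonene stereocenter, now β to both carbonyls and not epimerisable, becomes C1 with C3 as aldehyde and C12 as methyl ketone.

**Step 4**
Reactants: 6
Product: 7 (5R)-7,7-dimethoxy-5-(6-methylhepta-1,5-dien-2-yl)heptan-2-one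
Conditions: HC(OMe)3, PPTS (cat.), CH2Cl2, 0 °C → rt
Reagents that add atoms: trimethyl orthoformate, COC(OC)OC
Why: Chemoselective acetalisation, the aldehyde reacting far faster than the methyl ketone under mild acid with the orthoester, masks C3 for the strong-base steps.

**Step 5**
Reactants: 7
Product: 11 (7R)-9,9-dimethoxy-7-(6-methylhepta-1,5-dien-2-yl)non-3-yn-1-ol, via lithium enolate 8 (not isolated), via enol phosphate 9 (not isolated), via lithium acetylide 10 (not isolated)
Conditions: LiN(i-Pr)2 (1.05 equiv), THF, −78 °C; ClP(O)(OEt)2, −78 °C → rt; LiN(i-Pr)2 (2.2 equiv), −78 °C → rt; HMPA, ethylene oxide, −78 °C → rt; aq. NH4Cl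
Reagents that add atoms: ethylene oxide, C1CO1
Why: Negishi's methyl ketone to alkyne sequence (kinetic enolisation at CH3, O-phosphorylation, E2 elimination to the acetylide) followed by SN2 opening of ethylene oxide in the same flask turns the ketone methyl into C11 and adds C10 and C9 with a hydroxyl placed to direct the next step.

**Step 6**
Reactants: 11
Product: 13 (3Z,7R)-9,9-dimethoxy-4-methyl-7-(6-methylhepta-1,5-dien-2-yl)non-3-en-1-ol, via alkenylmagnesium alkoxide 12 (not isolated)
Conditions: MeMgBr (5 equiv), Fe(acac)3 (20 mol %), THF, −78 → 0 °C; aq. NH4Cl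
Reagents that add atoms: methylmagnesium bromide, C[Mg]Br
Why: Alkoxide-directed iron-catalysed syn-carbomagnesiation of a homopropargylic alcohol delivers CH3 to the distal alkyne carbon (C12) and the metal to the proximal one (C11) in a five-membered chelate, so protonation leaves C10 and C13 cis, which is the 11Z trisubstituted alkene; no stereocenter is involved.

**Step 7**
Reactants: 13
Product: 14 (3Z,7R)-1-iodo-9,9-dimethoxy-4-methyl-7-(6-methylhepta-1,5-dien-2-yl)non-3-ene
Conditions: I2, PPh3, imidazole, CH2Cl2, 0 °C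
Reagents that add atoms: iodine, II
Why: Appel-type iodination (Garegg–Samuelsson conditions) converts the primary alcohol into the iodide by SN2 displacement of the oxyphosphonium, with imidazole buffering so that acetal and alkenes survive.

**Step 8**
Reactants: 15 pent-3-yn-1-ol
Product: 17 (3E)-4-iodopent-3-en-1-ol, via alkenylzirconocene 16 (not isolated)
Conditions: Cp2Zr(H)Cl (2.3 equiv), THF, rt → 40 °C; then I2, 0 °C
Reagents that add atoms: iodine, II
Why: Schwartz hydrozirconation adds Zr–H syn and, after equilibration with excess reagent, places zirconium on the less hindered methyl-bearing carbon, and iodinolysis with retention gives the E vinyl iodide that later fixes the 7E geometry.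

**Step 9**
Reactants: 17
Product: 18 (2E)-2,5-diiodopent-2-ene
Conditions: I2, PPh3, imidazole, CH2Cl2, 0 °C
Reagents that add atoms: iodine, II
Why: Appel-type iodination of the primary alcohol (SN2) leaves the vinyl iodide and its geometry untouched.

**Step 10**
Reactants: 18; 19 methyl 2-[bis(2,2,2-trifluoroethoxy)phosphoryl]acetate
Product: 21 methyl (5E)-2-[bis(2,2,2-trifluoroethoxy)phosphoryl]-6-iodohept-5-enoate, via sodium phosphonoacetate enolate 20 (not isolated)
Conditions: NaH, THF, 0 °C (19, 2 equiv); then 18, DMF, 40 °C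
Reagents that add atoms: none
Why: C-alkylation of the stabilised phosphonoacetate carbanion by the primary alkyl iodide (SN2; the vinyl iodide is inert and excess nucleophile suppresses dialkylation) gives the α-substituted Still–Gennari reagent as a racemate whose phosphonate carbon becomes sp2 later.

**Step 11**
Reactants: 14; 21
Product: 23 methyl (5E,9Z,13R)-2-[bis(2,2,2-trifluoroethoxy)phosphoryl]-15,15-dimethoxy-6,10-dimethyl-13-(6-methylhepta-1,5-dien-2-yl)pentadeca-5,9-dienoate, via alkylzinc iodide 22 (not isolated)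
Conditions: Zn dust, LiCl, THF, 40 °C; then 21, Pd(OAc)2 (3 mol %), SPhos (6 mol %), THF, rt
Reagents that add atoms: none
Why: LiCl-assisted zinc insertion into the primary iodide and Negishi sp3–sp2 cross-coupling with the vinyl iodide proceed with retention at the alkene, forming C8–C9 and the 7E alkene, and the mild alkylzinc tolerates the acetal, the ester and the acidic phosphonoacetate C–H.

**Step 12**
Reactants: 23
Product: 24 methyl (5E,9Z,13R)-2-[bis(2,2,2-trifluoroethoxy)phosphoryl]-6,10-dimethyl-13-(6-methylhepta-1,5-dien-2-yl)-15-oxopentadeca-5,9-dienoate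
Conditions: TsOH·H2O (cat.), THF/H2O, rt
Reagents that add atoms: water, O
Why: Acid-catalysed acetal hydrolysis frees the C3 aldehyde under conditions too mild to isomerise the alkenes or cleave the trifluoroethyl phosphonate, and C1 is β to the carbonyl so it cannot epimerise.

**Step 13**
Reactants: 24
Product: 25 methyl (1Z,4R,7Z,11E)-7,11-dimethyl-4-(6-methylhepta-1,5-dien-2-yl)cyclotetradeca-1,7,11-triene-1-carboxylate
Conditions: KN(SiMe3)2 (1.1 equiv, added over 4 h), 18-crown-6, THF (1 mM), −78 → −20 °C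
Reagents that add atoms: none
Why: Intramolecular Still–Gennari olefination (Z-selective Horner–Wadsworth–Emmons) closes the 14-membered ring at C3=C4 because the trifluoroethyl phosphonate eliminates from the kinetically formed adduct before it can equilibrate, placing the ester cis to C2, while high dilution favours cyclisation over oligomerisation.

**Step 14**
Reactants: 25
Product: 26 [(1Z,4R,7Z,11E)-7,11-dimethyl-4-(6-methylhepta-1,5-dien-2-yl)cyclotetradeca-1,7,11-trien-1-yl]methanol
Conditions: i-Bu2AlH (2.5 equiv), CH2Cl2, −78 °C; aq. potassium sodium tartrate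
Reagents that add atoms: none
Why: 1,2-Reduction of the α,β-unsaturated ester by i-Bu2AlH gives the allylic alcohol with the C3=C4 geometry and the C1 stereocenter unchanged.

**Compound list**
1 | (1S,2S,4R)-1-methyl-4-(prop-1-en-2-yl)cyclohexane-1,2-diol (limonene-1,2-diol) | C[C@]1(O)CC[C@@H](C(C)=C)C[C@@H]1O | starting material
2 | (3aS,5R,7aS)-2,2,7a-trimethyl-5-(prop-1-en-2-yl)hexahydro-1,3-benzodioxole | C[C@]1(OC(C)(C)O2)CC[C@@H](C(C)=C)C[C@@H]12 | intermediate
3 | 1-bromo-3-methylbut-2-ene (prenyl bromide) | CC(C)=CCBr | starting material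
4 | {2-[(3aS,5R,7aS)-2,2,7a-trimethylhexahydro-1,3-benzodioxol-5-yl]prop-2-en-1-yl}lithium (allyllithium, not isolated) | C[C@]1(OC(C)(C)O2)CC[C@@H](C(C[Li])=C)C[C@@H]12 | intermediate
5 | (3aS,5R,7aS)-2,2,7a-trimethyl-5-(6-methylhepta-1,5-dien-2-yl)hexahydro-1,3-benzodioxole | C[C@]1(OC(C)(C)O2)CC[C@@H](C(CCC=C(C)C)=C)C[C@@H]12 | intermediate
6 | (3R)-3-(6-methylhepta-1,5-dien-2-yl)-6-oxoheptanal | C=C(CCC=C(C)C)[C@H](CCC(C)=O)CC=O | intermediate
7 | (5R)-7,7-dimethoxy-5-(6-methylhepta-1,5-dien-2-yl)heptan-2-one | C=C(CCC=C(C)C)[C@H](CCC(C)=O)CC(OC)OC | intermediate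
8 | lithium (5R)-7,7-dimethoxy-5-(6-methylhepta-1,5-dien-2-yl)hept-1-en-2-olate (not isolated) | C=C(CCC=C(C)C)[C@H](CCC(=C)O[Li])CC(OC)OC | intermediate
9 | diethyl (5R)-7,7-dimethoxy-5-(6-methylhepta-1,5-dien-2-yl)hept-1-en-2-yl phosphate (not isolated) | C=C(CCC=C(C)C)[C@H](CCC(=C)OP(=O)(OCC)OCC)CC(OC)OC | intermediate
10 | [(5R)-7,7-dimethoxy-5-(6-methylhepta-1,5-dien-2-yl)hept-1-yn-1-yl]lithium (not isolated) | C=C(CCC=C(C)C)[C@H](CCC#C[Li])CC(OC)OC | intermediate
11 | (7R)-9,9-dimethoxy-7-(6-methylhepta-1,5-dien-2-yl)non-3-yn-1-ol | C=C(CCC=C(C)C)[C@H](CCC#CCCO)CC(OC)OC | intermediate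
12 | bromomagnesium (3E,7R)-3-(bromomagnesio)-9,9-dimethoxy-4-methyl-7-(6-methylhepta-1,5-dien-2-yl)non-3-en-1-olate (not isolated) | C=C(CCC=C(C)C)[C@H](CC/C(C)=C(/[Mg]Br)CCO[Mg]Br)CC(OC)OC | intermediate
13 | (3Z,7R)-9,9-dimethoxy-4-methyl-7-(6-methylhepta-1,5-dien-2-yl)non-3-en-1-ol | C=C(CCC=C(C)C)[C@H](CC/C(C)=C\CCO)CC(OC)OC | intermediate
14 | (3Z,7R)-1-iodo-9,9-dimethoxy-4-methyl-7-(6-methylhepta-1,5-dien-2-yl)non-3-ene | C=C(CCC=C(C)C)[C@H](CC/C(C)=C\CCI)CC(OC)OC | intermediate
15 | pent-3-yn-1-ol | CC#CCCO | starting material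
16 | chlorobis(cyclopentadienyl)zirconium alkoxide of (3E)-4-[chlorobis(cyclopentadienyl)zirconio]pent-3-en-1-ol (not isolated) | C/C(=C\CCO[Zr](Cl)(C1C=CC=C1)C1C=CC=C1)[Zr](Cl)(C1C=CC=C1)C1C=CC=C1 | intermediate
17 | (3E)-4-iodopent-3-en-1-ol | C/C(I)=C\CCO | intermediate
18 | (2E)-2,5-diiodopent-2-ene | C/C(I)=C\CCI | intermediate
19 | methyl 2-[bis(2,2,2-trifluoroethoxy)phosphoryl]acetate | COC(=O)CP(=O)(OCC(F)(F)F)OCC(F)(F)F | starting material
20 | sodium enolate of 19 (not isolated) | [Na+].COC(=O)[CH-]P(=O)(OCC(F)(F)F)OCC(F)(F)F | intermediate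
21 | methyl (5E)-2-[bis(2,2,2-trifluoroethoxy)phosphoryl]-6-iodohept-5-enoate (racemic at C2) | COC(=O)C(CC/C=C(\C)I)P(=O)(OCC(F)(F)F)OCC(F)(F)F | intermediate
22 | iodo[(3Z,7R)-9,9-dimethoxy-4-methyl-7-(6-methylhepta-1,5-dien-2-yl)non-3-en-1-yl]zinc (not isolated) | C=C(CCC=C(C)C)[C@H](CC/C(C)=C\CC[Zn]I)CC(OC)OC | intermediate
23 | methyl (5E,9Z,13R)-2-[bis(2,2,2-trifluoroethoxy)phosphoryl]-15,15-dimethoxy-6,10-dimethyl-13-(6-methylhepta-1,5-dien-2-yl)pentadeca-5,9-dienoate (both C2 epimers) | C=C(CCC=C(C)C)[C@H](CC/C(C)=C\CC/C(C)=C/CCC(C(=O)OC)P(=O)(OCC(F)(F)F)OCC(F)(F)F)CC(OC)OC | intermediate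
24 | methyl (5E,9Z,13R)-2-[bis(2,2,2-trifluoroethoxy)phosphoryl]-6,10-dimethyl-13-(6-methylhepta-1,5-dien-2-yl)-15-oxopentadeca-5,9-dienoate (both C2 epimers) | C=C(CCC=C(C)C)[C@H](CC/C(C)=C\CC/C(C)=C/CCC(C(=O)OC)P(=O)(OCC(F)(F)F)OCC(F)(F)F)CC=O | intermediate
25 | methyl (1Z,4R,7Z,11E)-7,11-dimethyl-4-(6-methylhepta-1,5-dien-2-yl)cyclotetradeca-1,7,11-triene-1-carboxylate | C=C(CCC=C(C)C)[C@H]1C/C=C(\C(=O)OC)CC/C=C(\C)CC/C=C(/C)CC1 | intermediate
26 | [(1Z,4R,7Z,11E)-7,11-dimethyl-4-(6-methylhepta-1,5-dien-2-yl)cyclotetradeca-1,7,11-trien-1-yl]methanol (CNP0217603.2) | C=C(CCC=C(C)C)[C@H]1C/C=C(\CO)CC/C=C(\C)CC/C=C(/C)CC1 | target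

**Totals**
Total steps: 14. Longest linear sequence: 11 steps (1–7, then 11–14) from diol 1; the phosphonate branch (steps 8–10) is 3 steps.

**Three steps most likely to fail**

Step 13 (macrocyclising olefination; the risks are oligomers and an eroded Z/E ratio inside the ring). The fallback makes the enoate intermolecularly and closes the ring at C8–C9 instead. It sets out from iodide 14: TsOH·H2O in THF/H2O gives the iodo aldehyde F1. Intermolecular Still–Gennari olefination of F1 with phosphonate 21 (KN(SiMe3)2, 18-crown-6, THF, −78 °C) gives the acyclic Z enoate F2, which carries the primary iodide and the vinyl iodide. Zn/LiCl inserts only into the primary iodide to give the alkylzinc iodide F3, which is added slowly to Pd(OAc)2/SPhos in THF at 1 mM (intramolecular Negishi coupling) and comes back to the route at macrocyclic ester 25.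

Step 6 (iron-catalysed carbomagnesiation; the risks are regiochemistry, incomplete conversion and Z/E leakage). The fallback builds the 11Z alkene by cuprate addition to an ynoate and then adds C9. It sets out from keto acetal 7: the lithium acetylide 10, made as in step 5, is quenched with methyl chloroformate to give the ynoate F4. Me2CuLi (THF, −78 °C) adds syn to give the Z enoate F5, and i-Bu2AlH gives the allylic alcohol F6. CBr4/PPh3 gives the allylic bromide F7. (i-PrO)Me2SiCH2MgCl with Li2CuCl4 (cat.) displaces bromide at the primary carbon to give the silane F8, and Tamao oxidation (KF, KHCO3, H2O2, THF/MeOH) comes back to the route at alcohol 13.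

Step 11 (Negishi coupling next to an acidic phosphonoacetate C–H; the risk is protonation of the zinc reagent). The fallback couples first and installs the phosphonate afterwards. It sets out from vinyl iodide 17 and iodide 14: t-BuMe2SiCl/imidazole turns 17 into the silyl ether F9. The alkylzinc iodide 22 made from 14 couples with F9 (Pd(OAc)2, SPhos, THF) to give the diene silyl ether F10. Bu4NF gives the alcohol F11, and I2/PPh3/imidazole gives the iodide F12. Alkylation of enolate 20 with F12 (THF/DMF, 40 °C) comes back to the route at phosphonate 23.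

**Further compounds**
F1 | step 13 | (3R,6Z)-9-iodo-6-methyl-3-(6-methylhepta-1,5-dien-2-yl)non-6-enal | C=C(CCC=C(C)C)[C@H](CC/C(C)=C\CCI)CC=O
F2 | step 13 | methyl (2Z,5R,8Z)-11-iodo-2-[(3E)-4-iodopent-3-en-1-yl]-8-methyl-5-(6-methylhepta-1,5-dien-2-yl)undeca-2,8-dienoate | C=C(CCC=C(C)C)[C@H](CC/C(C)=C\CCI)C/C=C(\C(=O)OC)CC/C=C(\C)I
F3 | step 13 | alkylzinc iodide of F2 (zinc in place of the primary iodine) | C=C(CCC=C(C)C)[C@H](CC/C(C)=C\CC[Zn]I)C/C=C(\C(=O)OC)CC/C=C(\C)I
F4 | step 6 | methyl (6R)-8,8-dimethoxy-6-(6-methylhepta-1,5-dien-2-yl)oct-2-ynoate | C=C(CCC=C(C)C)[C@H](CCC#CC(=O)OC)CC(OC)OC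
F5 | step 6 | methyl (2Z,6R)-8,8-dimethoxy-3-methyl-6-(6-methylhepta-1,5-dien-2-yl)oct-2-enoate | C=C(CCC=C(C)C)[C@H](CC/C(C)=C\C(=O)OC)CC(OC)OC
F6 | step 6 | (2Z,6R)-8,8-dimethoxy-3-methyl-6-(6-methylhepta-1,5-dien-2-yl)oct-2-en-1-ol | C=C(CCC=C(C)C)[C@H](CC/C(C)=C\CO)CC(OC)OC
F7 | step 6 | (2Z,6R)-1-bromo-8,8-dimethoxy-3-methyl-6-(6-methylhepta-1,5-dien-2-yl)oct-2-ene | C=C(CCC=C(C)C)[C@H](CC/C(C)=C\CBr)CC(OC)OC
F8 | step 6 | [(3Z,7R)-9,9-dimethoxy-4-methyl-7-(6-methylhepta-1,5-dien-2-yl)non-3-en-1-yl](dimethyl)(propan-2-yloxy)silane | C=C(CCC=C(C)C)[C@H](CC/C(C)=C\CC[Si](C)(C)OC(C)C)CC(OC)OC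
F9 | step 11 | tert-butyl{[(3E)-4-iodopent-3-en-1-yl]oxy}dimethylsilane | C/C(I)=C\CCO[Si](C)(C)C(C)(C)C
F10 | step 11 | tert-butyl{[(3E,7Z,11R)-13,13-dimethoxy-4,8-dimethyl-11-(6-methylhepta-1,5-dien-2-yl)trideca-3,7-dien-1-yl]oxy}dimethylsilane | C=C(CCC=C(C)C)[C@H](CC/C(C)=C\CC/C(C)=C/CCO[Si](C)(C)C(C)(C)C)CC(OC)OC
F11 | step 11 | (3E,7Z,11R)-13,13-dimethoxy-4,8-dimethyl-11-(6-methylhepta-1,5-dien-2-yl)trideca-3,7-dien-1-ol | C=C(CCC=C(C)C)[C@H](CC/C(C)=C\CC/C(C)=C/CCO)CC(OC)OC
F12 | step 11 | (3E,7Z,11R)-1-iodo-13,13-dimethoxy-4,8-dimethyl-11-(6-methylhepta-1,5-dien-2-yl)trideca-3,7-diene | C=C(CCC=C(C)C)[C@H](CC/C(C)=C\CC/C(C)=C/CCI)CC(OC)OC
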